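C4=O is read back as an exocyclic C4=CH–CH3 alkene. C3–C1' is then reopened by a retro-aromatic-Claisen step to an O2'–CH(CH3)–C4 ether, which a Mitsunobu disconnection splits into ring B phenol 8 and allylic alcohol 16. Further back, C5'–CMe2 is cut by a second retro-Claisen step and C4–acetyl by a Stille disconnection.
Enabling feature: ring B has a free hydroxyl on C2', ortho to C1', which is bonded to C3, and C3 is next to C4. The run O2'–C2'–C1'–C3–C4 plus one exocyclic carbon on C4 is the product pattern of an aromatic Claisen rearrangement. The C3' methoxy group leaves C1' as the only open ortho carbon of O2', just as C5' is the only open ortho carbon of O4'.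
Forward order: no ring is built. Ring B comes from 2-methoxyresorcinol, and rings A and C arrive together in 7-hydroxychroman-4-one. The halves are tied through O2' (step 10), the tie is traded for C3–C1' (step 11), and the surplus two-carbon unit is cut off to unveil the ketone.
Stereochemistry: C3 is the only stereocentre. A CBS reduction sets an (S)-carbinol, the Mitsunobu reaction inverts it to (R), and the suprafacial [3,3] shift relays it to C3 as (3R). The spent carbinol carbon leaves as acetaldehyde, and every step after the ketone appears is neutral or buffered.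

Key step: step 11

Remark: the stereocentre in the given SMILES is read as (3R). Isoflavonoid numbering is used (chromanone = rings A and C, primed atoms = ring B), and the exocyclic carbon on C4 is called Cα.

Step 1
Reactants: 1 2-methoxyresorcinol (2-methoxybenzene-1,3-diol); 2 prenyl bromide (1-bromo-3-methylbut-2-ene)
Product: 3 2-methoxy-3-(3-methylbut-2-enyloxy)phenol
Conditions: 1 (2 equiv), K2CO3 (1 equiv), acetone, reflux
Reagents that add atoms: none
Why: Williamson ether synthesis: with the symmetrical diphenol in excess and only one equivalent of a weak base, the reactive allylic bromide should be consumed by O-alkylation at one phenoxide, and the much more polar surplus 1 is recovered on chromatography.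

Step 2
Reactants: 3 2-methoxy-3-(3-methylbut-2-enyloxy)phenol
Product: 4 2-methoxy-3-(3-methylbut-2-enyloxy)phenyl pivalate
Conditions: PivCl, Et3N, 4-(dimethylamino)pyridine (cat.), CH2Cl2, 0 °C to rt
Reagents that add atoms: pivaloyl chloride, CC(C)(C)C(=O)Cl
Why: DMAP-catalysed O-acylation of the remaining phenol, the pivalate being chosen because it should withstand the hot amine of step 3, cannot migrate to the meta-related O4' and resists the carbonate base of step 4.

Step 3
Reactants: 4 2-methoxy-3-(3-methylbut-2-enyloxy)phenyl pivalate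
Product: 6 3-hydroxy-2-methoxy-4-(2-methylbut-3-en-2-yl)phenyl pivalate, via ortho-dienone 5 (not isolated)
Conditions: PhNEt2, 190 °C, sealed tube, Ar
Reagents that add atoms: none
Why: Aromatic Claisen rearrangement: the [3,3] shift turns the prenyl unit around and delivers its tertiary carbon to the only hydrogen-bearing ortho carbon of O4' (the other one carries OMe), which builds the quaternary centre on C5', while the basic solvent speeds enolisation of dienone 5 so that a second shift to the para carbon should be outrun.

Step 4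
Reactants: 6 3-hydroxy-2-methoxy-4-(2-methylbut-3-en-2-yl)phenyl pivalate
Product: 7 2,3-dimethoxy-4-(2-methylbut-3-en-2-yl)phenyl pivalate
Conditions: MeI, K2CO3, DMF, rt to 40 °C
Reagents that add atoms: methyl iodide, CI
Why: Williamson O-methylation: the phenoxide between OMe and the tertiary alkyl group is crowded but methyl iodide is small, and anhydrous carbonate leaves the pivalate and the vinyl group alone.

Step 5
Reactants: 7 2,3-dimethoxy-4-(2-methylbut-3-en-2-yl)phenyl pivalate
Product: 8 2,3-dimethoxy-4-(2-methylbut-3-en-2-yl)phenol (ring B fragment)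
Conditions: KOH, MeOH/H2O, rt; then 1 M HCl
Reagents that add atoms: none
Why: Saponification of an aryl ester, in which the good phenoxide leaving group allows even a pivalate to be hydrolysed under mild conditions that affect nothing else in 7.

Step 6
Reactants: 9 7-hydroxychroman-4-one
Product: 10 7-(triisopropylsilyloxy)chroman-4-one
Conditions: TIPSCl, imidazole, DMF, rt
Reagents that add atoms: triisopropylsilyl chloride, CC(C)[Si](Cl)(C(C)C)C(C)C
Why: Imidazole-promoted O-silylation of the acidic 7-phenol, the bulky triisopropylsilyl group being chosen to last through amide base, dilute acid, borane reduction and 160 °C.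

Step 7
Reactants: 10 7-(triisopropylsilyloxy)chroman-4-one
Product: 12 7-(triisopropylsilyloxy)-2H-chromen-4-yl trifluoromethanesulfonate, via lithium enolate 11 (not isolated)
Conditions: LiHMDS, THF, −78 °C; then N-(5-chloropyridin-2-yl)bis(trifluoromethanesulfonimide) (Comins reagent), −78 °C; aq. NH4Cl
Reagents that add atoms: N-(5-chloropyridin-2-yl)bis(trifluoromethanesulfonimide), O=S(=O)(N(c1ccc(Cl)cn1)S(=O)(=O)C(F)(F)F)C(F)(F)F
Why: Kinetic enolisation followed by O-triflation: C3 is the only enolisable position, and the very reactive pyridyl triflimide should trap enolate 11 at −78 °C before it can expel the ring C phenoxide by β-elimination.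

Step 8
Reactants: 12 7-(triisopropylsilyloxy)-2H-chromen-4-yl trifluoromethanesulfonate; 13 tributyl(1-ethoxyvinyl)stannane
Product: 15 1-[7-(triisopropylsilyloxy)-2H-chromen-4-yl]ethanone, via 2-ethoxydiene 14 (not isolated)
Conditions: Pd(PPh3)4 (5 mol %), LiCl (3 equiv), THF, reflux; then 1 M HCl, THF, rt
Reagents that add atoms: water, O
Why: Stille coupling of a vinyl triflate (chloride keeps the vinylpalladium species in the cycle) with an acetyl-anion equivalent, followed by hydrolysis of the very acid-labile 2-ethoxydiene 14 under conditions that an aryl triisopropylsilyl ether tolerates.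

Step 9
Reactants: 15 1-[7-(triisopropylsilyloxy)-2H-chromen-4-yl]ethanone
Product: 16 (1S)-1-[7-(triisopropylsilyloxy)-2H-chromen-4-yl]ethanol
Conditions: (R)-2-methyl-CBS-oxazaborolidine [(R)-1-methyl-3,3-diphenyltetrahydro-1H,3H-pyrrolo[1,2-c][1,3,2]oxazaborole] (20 mol %), catecholborane, toluene, −78 °C; aqueous work-up
Reagents that add atoms: none
Why: Corey–Bakshi–Shibata reduction: the ketone binds to the ring boron with the large chromenyl group turned away from the catalyst, so the (R)-oxazaborolidine should deliver hydride in the sense that turns acetophenone into (S)-1-phenylethanol and give the (S)-carbinol, and catecholborane at −78 °C reduces enones 1,2 without hydroborating the alkene.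

Step 10
Reactants: 8 2,3-dimethoxy-4-(2-methylbut-3-en-2-yl)phenol; 16 (1S)-1-[7-(triisopropylsilyloxy)-2H-chromen-4-yl]ethanol
Product: 17 4-{(1R)-1-[2,3-dimethoxy-4-(2-methylbut-3-en-2-yl)phenoxy]ethyl}-7-(triisopropylsilyloxy)-2H-chromene
Conditions: PPh3, DIAD, toluene, −20 °C to rt
Reagents that add atoms: none
Why: Mitsunobu reaction: the phenoxide of 8 displaces the alkoxyphosphonium group in an SN2 process that inverts Cα from (S) to (R), ionisation being disfavoured because ring A sits on the central, nodal carbon of the would-be allyl cation and because the medium is cold and apolar.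

Step 11
Reactants: 17 4-{(1R)-1-[2,3-dimethoxy-4-(2-methylbut-3-en-2-yl)phenoxy]ethyl}-7-(triisopropylsilyloxy)-2H-chromene
Product: 20 6-[(3R,4E)-4-ethylidene-7-(triisopropylsilyloxy)chroman-3-yl]-2,3-dimethoxy-4-(2-methylbut-3-en-2-yl)phenol, via ortho-dienone 18 (not isolated), via trimethylsilyl ether 19 (not isolated)
Conditions: N,O-bis(trimethylsilyl)acetamide (BSA, 3 equiv), mesitylene (degassed), 160 °C, Ar; then K2CO3 (5 mol %), MeOH, 0 °C
Reagents that add atoms: none
Why: Aromatic Claisen rearrangement: in a concerted, suprafacial [3,3] shift over the six atoms O2', Cα, C4, C3, C1' and C2', the Cα–O2' bond breaks while C3–C1' forms on the same face of the allyl unit, the alkene moves from C3=C4 to C4=Cα, and dienone 18 (H on C1') enolises irreversibly to the phenol, which BSA holds as silyl ether 19 until the methanolysis. The closest known reaction types are the thermal rearrangement of 4-(aryloxymethyl)-2H-chromenes to 3-(2-hydroxyaryl)-4-methylenechromans and the 1,3-chirality transfer in aromatic Claisen rearrangements of enantioenriched secondary allyl aryl ethers. No ring is closed, the cyclic transition state merely converts the O2' tether into the C3–C1' bond. The new stereocentre C3 is controlled by the (R)-configured Cα through a single reactive rotamer: the peri C5–H of ring A keeps the Cα methyl group out of its sector and turns it toward C3–H, which fixes the face on which O2' departs and C1' arrives and should give (3R) together with the (E)-ethylidene, and chair and boat arrays converge on the same C3 configuration because C1' becomes planar again. Site selectivity on ring B follows from the C3' methoxy group, which blocks the second ortho carbon, and the allyl aryl ether embedded in ring C is inert because C4 cannot reach C8. Chemoselectivity against ionisation, elimination to the 4-vinylchromene, addition of the freed phenol to C4 and the abnormal Claisen pathway is sought through the apolar solvent and through BSA, which scavenges traces of acid and caps the phenol as it forms.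

Step 12
Reactants: 20 6-[(3R,4E)-4-ethylidene-7-(triisopropylsilyloxy)chroman-3-yl]-2,3-dimethoxy-4-(2-methylbut-3-en-2-yl)phenol
Product: 21 (3R,4E)-3-[2-(tert-butyldimethylsilyloxy)-3,4-dimethoxy-5-(2-methylbut-3-en-2-yl)phenyl]-4-ethylidene-7-(triisopropylsilyloxy)chroman
Conditions: TBSCl, imidazole, DMF, 40 °C
Reagents that add atoms: tert-butyldimethylsilyl chloride, CC(C)(C)[Si](C)(C)Cl
Why: Imidazole-promoted O-silylation: the guaiacol-type 2'-phenol has to be masked because periodate would oxidise it and because it could add to C4, and a tert-butyldimethylsilyl ether can later leave together with the 7-silyl group.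

Step 13
Reactants: 21 (3R,4E)-3-[2-(tert-butyldimethylsilyloxy)-3,4-dimethoxy-5-(2-methylbut-3-en-2-yl)phenyl]-4-ethylidene-7-(triisopropylsilyloxy)chroman
Product: 22 (3R,4S)-3-[2-(tert-butyldimethylsilyloxy)-3,4-dimethoxy-5-(2-methylbut-3-en-2-yl)phenyl]-4-[(1S)-1-hydroxyethyl]-7-(triisopropylsilyloxy)chroman-4-ol
Conditions: OsO4 (2 mol %), NMO (1.05 equiv), MeSO2NH2, acetone/H2O, 0 °C
Reagents that add atoms: osmium tetroxide, O=[Os](=O)(=O)=O; N-methylmorpholine N-oxide, C[N+]1([O-])CCOCC1; water, O
Why: Upjohn dihydroxylation: electrophilic OsO4 should prefer the trisubstituted ethylidene conjugated to the donor-substituted ring A over the monosubstituted neopentyl vinyl group, the near-stoichiometric amine oxide stops the reaction after one alkene, and syn addition opposite the pseudo-axial ring B sets the (4S,αS) centres, both of which vanish in step 14.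

Step 14
Reactants: 22 (3R,4S)-3-[2-(tert-butyldimethylsilyloxy)-3,4-dimethoxy-5-(2-methylbut-3-en-2-yl)phenyl]-4-[(1S)-1-hydroxyethyl]-7-(triisopropylsilyloxy)chroman-4-ol
Product: 23 (3R)-3-[2-(tert-butyldimethylsilyloxy)-3,4-dimethoxy-5-(2-methylbut-3-en-2-yl)phenyl]-7-(triisopropylsilyloxy)chroman-4-one (bis-silyl pervilleanone)
Conditions: NaIO4, THF/pH 7 phosphate buffer, 0 °C to rt
Reagents that add atoms: none
Why: Malaprade glycol cleavage through a cyclic periodate ester, which unveils the C4 ketone and releases Cα as acetaldehyde at neutral pH so that the now acidic C3–H is not exchanged.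

Step 15
Reactants: 23 (3R)-3-[2-(tert-butyldimethylsilyloxy)-3,4-dimethoxy-5-(2-methylbut-3-en-2-yl)phenyl]-7-(triisopropylsilyloxy)chroman-4-one
Product: 24 pervilleanone, (3R)-7-hydroxy-3-[2-hydroxy-3,4-dimethoxy-5-(2-methylbut-3-en-2-yl)phenyl]chroman-4-one
Conditions: TBAF (2.5 equiv), AcOH (3 equiv), THF, 0 °C
Reagents that add atoms: none
Why: Fluoride-mediated desilylation, fast for aryl silyl ethers because phenoxides leave readily, with acetic acid protonating each phenoxide as it forms so that no base able to enolise C4=O and epimerise C3 builds up.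

Compound list
1 | 2-methoxyresorcinol | COc1c(O)cccc1O | starting material
2 | prenyl bromide | CC(C)=CCBr | starting material
3 | 2-methoxy-3-(3-methylbut-2-enyloxy)phenol | CC(C)=CCOc1cccc(O)c1OC | intermediate
4 | 2-methoxy-3-(3-methylbut-2-enyloxy)phenyl pivalate | CC(C)=CCOc1cccc(OC(=O)C(C)(C)C)c1OC | intermediate
5 | ortho-dienone, 2-methoxy-6-(2-methylbut-3-en-2-yl)-3-pivaloyloxycyclohexa-2,4-dien-1-one (racemic, not isolated) | C=CC(C)(C)C1C=CC(OC(=O)C(C)(C)C)=C(OC)C1=O | intermediate
6 | 3-hydroxy-2-methoxy-4-(2-methylbut-3-en-2-yl)phenyl pivalate | C=CC(C)(C)c1ccc(OC(=O)C(C)(C)C)c(OC)c1O | intermediate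
7 | 2,3-dimethoxy-4-(2-methylbut-3-en-2-yl)phenyl pivalate | C=CC(C)(C)c1ccc(OC(=O)C(C)(C)C)c(OC)c1OC | intermediate
8 | 2,3-dimethoxy-4-(2-methylbut-3-en-2-yl)phenol | C=CC(C)(C)c1ccc(O)c(OC)c1OC | intermediate
9 | 7-hydroxychroman-4-one | O=C1CCOc2cc(O)ccc21 | starting material
10 | 7-(triisopropylsilyloxy)chroman-4-one | O=C1CCOc2cc(O[Si](C(C)C)(C(C)C)C(C)C)ccc21 | intermediate
11 | lithium enolate of 10 (not isolated) | [Li+].[O-]C1=CCOc2cc(O[Si](C(C)C)(C(C)C)C(C)C)ccc21 | intermediate
12 | 7-(triisopropylsilyloxy)-2H-chromen-4-yl trifluoromethanesulfonate | CC(C)[Si](C(C)C)(C(C)C)Oc1ccc2c(c1)OCC=C2OS(=O)(=O)C(F)(F)F | intermediate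
13 | tributyl(1-ethoxyvinyl)stannane | CCCC[Sn](CCCC)(CCCC)C(=C)OCC | starting material
14 | 4-(1-ethoxyvinyl)-7-(triisopropylsilyloxy)-2H-chromene (not isolated) | C=C(OCC)C1=CCOc2cc(O[Si](C(C)C)(C(C)C)C(C)C)ccc21 | intermediate
15 | 1-[7-(triisopropylsilyloxy)-2H-chromen-4-yl]ethanone | CC(=O)C1=CCOc2cc(O[Si](C(C)C)(C(C)C)C(C)C)ccc21 | intermediate
16 | (1S)-1-[7-(triisopropylsilyloxy)-2H-chromen-4-yl]ethanol | C[C@H](O)C1=CCOc2cc(O[Si](C(C)C)(C(C)C)C(C)C)ccc21 | intermediate
17 | 4-{(1R)-1-[2,3-dimethoxy-4-(2-methylbut-3-en-2-yl)phenoxy]ethyl}-7-(triisopropylsilyloxy)-2H-chromene | C[C@@H](Oc1ccc(C(C)(C)C=C)c(OC)c1OC)C1=CCOc2cc(O[Si](C(C)C)(C(C)C)C(C)C)ccc21 | intermediate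
18 | ortho-dienone, (6S)-6-[(3S,4E)-4-ethylidene-7-(triisopropylsilyloxy)chroman-3-yl]-2,3-dimethoxy-4-(2-methylbut-3-en-2-yl)cyclohexa-2,4-dien-1-one (not isolated; drawn for the chair array; C3 has the same spatial arrangement as in 20, its descriptor differs only through CIP ranking) | C=CC(C)(C)C1=C[C@@H]([C@@H]2COc3cc(O[Si](C(C)C)(C(C)C)C(C)C)ccc3/C2=C/C)C(=O)C(OC)=C1OC | intermediate
19 | trimethylsilyl ether of 20 (3R,4E; not isolated) | C=CC(C)(C)c1cc([C@@H]2COc3cc(O[Si](C(C)C)(C(C)C)C(C)C)ccc3/C2=C/C)c(O[Si](C)(C)C)c(OC)c1OC | intermediate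
20 | 6-[(3R,4E)-4-ethylidene-7-(triisopropylsilyloxy)chroman-3-yl]-2,3-dimethoxy-4-(2-methylbut-3-en-2-yl)phenol | C=CC(C)(C)c1cc([C@@H]2COc3cc(O[Si](C(C)C)(C(C)C)C(C)C)ccc3/C2=C/C)c(O)c(OC)c1OC | intermediate
21 | (3R,4E)-3-[2-(tert-butyldimethylsilyloxy)-3,4-dimethoxy-5-(2-methylbut-3-en-2-yl)phenyl]-4-ethylidene-7-(triisopropylsilyloxy)chroman | C=CC(C)(C)c1cc([C@@H]2COc3cc(O[Si](C(C)C)(C(C)C)C(C)C)ccc3/C2=C/C)c(O[Si](C)(C)C(C)(C)C)c(OC)c1OC | intermediate
22 | (3R,4S)-3-[2-(tert-butyldimethylsilyloxy)-3,4-dimethoxy-5-(2-methylbut-3-en-2-yl)phenyl]-4-[(1S)-1-hydroxyethyl]-7-(triisopropylsilyloxy)chroman-4-ol | C=CC(C)(C)c1cc([C@@H]2COc3cc(O[Si](C(C)C)(C(C)C)C(C)C)ccc3[C@]2(O)[C@H](C)O)c(O[Si](C)(C)C(C)(C)C)c(OC)c1OC | intermediate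
23 | (3R)-3-[2-(tert-butyldimethylsilyloxy)-3,4-dimethoxy-5-(2-methylbut-3-en-2-yl)phenyl]-7-(triisopropylsilyloxy)chroman-4-one | C=CC(C)(C)c1cc([C@@H]2COc3cc(O[Si](C(C)C)(C(C)C)C(C)C)ccc3C2=O)c(O[Si](C)(C)C(C)(C)C)c(OC)c1OC | intermediate
24 | pervilleanone, (3R)-7-hydroxy-3-[2-hydroxy-3,4-dimethoxy-5-(2-methylbut-3-en-2-yl)phenyl]chroman-4-one | C=CC(C)(C)c1cc([C@@H]2COc3cc(O)ccc3C2=O)c(O)c(OC)c1OC | target

Total step count: 15. Longest linear sequence: 11 steps (steps 1–5 and 10–15, counted from 1). The ring A/C branch (steps 6–9) joins at step 10.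

Steps most likely to fail

Step 11. Heterolysis of the secondary allylic C–O bond, elimination of the phenol to the 4-vinylchromene, or leakage through the minor rotamer would each cost material or enantiopurity.
- The fallback gives up the tether, forms C3–C1' by enolate arylation and sets C3 by dynamic kinetic resolution. It sets out from phenol 8 and chromanone 10.
- Amine-assisted ortho-bromination of 8 (NBS, i-Pr2NH cat., CH2Cl2, −20 °C) should give 6-bromo-2,3-dimethoxy-4-(2-methylbut-3-en-2-yl)phenol F1. The para carbon is blocked and the other ortho carbon carries OMe.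
- Silylation (TBSCl, imidazole, DMF) should give its tert-butyldimethylsilyl ether F2.
- Palladium-catalysed ketone α-arylation of 10 with F2 (Pd(OAc)2, P(t-Bu)3·HBF4, K3PO4, toluene, 90 °C) should give the racemic bis-silyl isoflavanone F3.
- Noyori asymmetric transfer hydrogenation under racemising conditions (RuCl(p-cymene)[(R,R)-TsDPEN], HCO2H/Et3N) is a known way to turn racemic isoflavanones into cis-isoflavan-4-ols. It should give the (3R,4R)-cis-isoflavan-4-ol F4.
- Bicarbonate-buffered Dess–Martin oxidation restores the ketone without touching C3, and the route is rejoined at 23.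

Step 10. SN2' attack at C3, collapse of the alkoxyphosphonium ion to the diene, or partial ionisation would lower both the yield and the configurational purity of the ether.
- The fallback replaces inversion at an activated alcohol by a metal-allyl substitution with net retention. It sets out from ketone 15 and phenol 8.
- Reduction of 15 with the enantiomeric (S)-2-methyl-CBS-oxazaborolidine and catecholborane should give (1R)-1-[7-(triisopropylsilyloxy)-2H-chromen-4-yl]ethanol F5.
- Methyl chloroformate and pyridine convert it into the (R)-methyl carbonate F6.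
- Rhodium-catalysed enantiospecific allylic etherification (RhCl(PPh3)3, P(OMe)3, 8 deprotonated with NaHMDS, THF, 0 °C to rt) is a method developed for secondary allylic carbonates and ortho-substituted phenols. It should place the aryloxy group on the carbon that carried the leaving group with retention, although oxidative addition to this trisubstituted alkene may be slower than with the terminal alkenes usually used. The route is rejoined at 17.

Step 13. Competing osmylation of the vinyl group, or too slow a reaction at the crowded ethylidene, would spoil the differentiation of the two alkenes.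
- The fallback switches to an oxidant whose rate depends much more strongly on alkene substitution and donor conjugation. It sets out from 21.
- Epoxidation with dimethyldioxirane (acetone, −20 °C, neutral) should give the spiro-epoxide of 21 (oxygen opposite ring B; 3R,4S,αS) F7.
- Periodic acid in water-rich THF (H5IO6, 0 °C) opens and cleaves F7 directly. The high water content is meant to capture the benzylic cation at C4 before H3 can be lost. The diol stage is bypassed and the route is rejoined at 23.

Further compounds
F1 | step 11 | 6-bromo-2,3-dimethoxy-4-(2-methylbut-3-en-2-yl)phenol | C=CC(C)(C)c1cc(Br)c(O)c(OC)c1OC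
F2 | step 11 | [6-bromo-2,3-dimethoxy-4-(2-methylbut-3-en-2-yl)phenoxy](tert-butyl)dimethylsilane | C=CC(C)(C)c1cc(Br)c(O[Si](C)(C)C(C)(C)C)c(OC)c1OC
F3 | step 11 | racemic bis-silyl isoflavanone (racemate of 23) | C=CC(C)(C)c1cc(C2COc3cc(O[Si](C(C)C)(C(C)C)C(C)C)ccc3C2=O)c(O[Si](C)(C)C(C)(C)C)c(OC)c1OC
F4 | step 11 | (3R,4R)-3-[2-(tert-butyldimethylsilyloxy)-3,4-dimethoxy-5-(2-methylbut-3-en-2-yl)phenyl]-7-(triisopropylsilyloxy)chroman-4-ol (cis) | C=CC(C)(C)c1cc([C@@H]2COc3cc(O[Si](C(C)C)(C(C)C)C(C)C)ccc3[C@@H]2O)c(O[Si](C)(C)C(C)(C)C)c(OC)c1OC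
F5 | step 10 | (1R)-1-[7-(triisopropylsilyloxy)-2H-chromen-4-yl]ethanol | C[C@@H](O)C1=CCOc2cc(O[Si](C(C)C)(C(C)C)C(C)C)ccc21
F6 | step 10 | methyl (1R)-1-[7-(triisopropylsilyloxy)-2H-chromen-4-yl]ethyl carbonate | C[C@@H](OC(=O)OC)C1=CCOc2cc(O[Si](C(C)C)(C(C)C)C(C)C)ccc21
F7 | step 13 | spiro-epoxide of 21 (3R,4S,αS; oxygen opposite ring B) | C=CC(C)(C)c1cc([C@@H]2COc3cc(O[Si](C(C)C)(C(C)C)C(C)C)ccc3[C@@]24O[C@H]4C)c(O[Si](C)(C)C(C)(C)C)c(OC)c1OC
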